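- I started from the target: each part of it stands for one part of substrate and one part of reagent gone, so at equal charges, as in delta, gamma and epsilon, the fraction of substrate left and the fraction of reagent left are nearly one number, and that number is what I had to find.

| flask | substrate | reagent | free catalyst | remark | time |
|---|---|---|---|---|---|
| north-east | 0.079 M | 0.50 equiv | 0.1 mol% | run made earlier |  |
| south-east | 0.079 M | 0.75 equiv | 0.1 mol% | run made earlier |  |
| north | 0.079 M | 1 equiv | 0.15 mol% | run made earlier |  |
| delta | 0.079 M | 1.00 equiv | 0.1 mol% |  | 2.5 min |
| gamma | 0.079 M | 1.00 equiv | 0.1 mol% |  | 5.0 min |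
| epsilon | 0.079 M | 1.00 equiv | 0.1 mol% |  | 10 min |

| run | time / min | catalyst intermediate B / % | catalyst intermediate A / % | target / % | substrate / % |
|---|---|---|---|---|---|
| north-east | 0.250 | 0.3 | 0 | 0.9 | 98.5 |
| north-east | 0.417 | 0 | 0.3 | 1.2 | 99.3 |
| north-east | 0.667 | 0.8 | 0 | 1.6 | 97.8 |
| north-east | 1.00 | 0 | 0 | 2.6 | 97.3 |
| north-east | 2.00 | 0 | 0 | 5.2 | 94.1 |
| north-east | 3.00 | 0 | 0 | 7.0 | 91.4 |
| south-east | 0.500 | 0 | 0.4 | 1.7 | 98.6 |
| south-east | 1.00 | 0 | 0 | 4.0 | 96.5 |
| south-east | 1.50 | 0 | 0 | 6.1 | 94.0 |
| south-east | 2.00 | 0.3 | 0.6 | 7.4 | 92.5 |
| south-east | 2.50 | 0 | 0.5 | 9.1 | 90.6 |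
| south-east | 3.00 | 0.1 | 0 | 9.9 | 90.5 |
| north | 0.250 | 1.1 | 0.1 | 1.9 | 98.3 |
| north | 0.417 | 0.4 | 0 | 2.6 | 98.0 |
| north | 0.833 | 0.3 | 0.9 | 5.2 | 94.8 |
| north | 1.50 | 0.8 | 0 | 9.7 | 90.3 |
| north | 3.00 | 0 | 0 | 17.0 | 83.2 |

(standard deviation of a reading: 0.5 percentage points)

1. which of these there is most of at the end, counted by the substrate in it, delta (catalyst intermediate A / substrate / catalyst intermediate B / target)
2. which of these there is most of at the end, counted by the substrate in it, gamma (catalyst intermediate A / substrate / catalyst intermediate B / target)
3. which of these there is most of at the end, counted by the substrate in it, epsilon (catalyst intermediate A / substrate / catalyst intermediate B / target)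
4. how much there is at the end of the one of these that leads, in percent of the substrate charged: delta
5. how much there is at the end of the one of these that leads, in percent of the substrate charged: gamma
6. how much there is at the end of the one of these that leads, in percent of the substrate charged: epsilon

- percent here means substrate units held: one resting dimer counts as two
- what is said of target includes idle complex
- what may be going on: substrate + free catalyst -> catalyst intermediate A; reagent + catalyst intermediate A <-> catalyst intermediate B; catalyst intermediate B -> free catalyst + target; 2 catalyst intermediate A <-> resting dimer; free catalyst + target <-> idle complex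

- At the early end, target after 1.00 min read 2.6 % with 0.50 equiv of reagent and 4.0 % with 0.75 equiv, a ratio of 1.54 against a ratio of charges of 1.50, so I read the rate as proportional to the reagent present.
- At the late end, target can't pass the reagent charge, so a straight line had to bend, and the join of both ends is an exponential fall of reagent. The last readings gave 0.0503 /min in the north-east run and 0.0472 /min in the south-east run.
- I carried their mean, 0.0487 /min: my reagent clock, the fraction of the reagent still present that goes per minute at this loading, a pseudo-first-order constant.
- My first doubt was the gap between those two values, 6.37 % of the mean. But a reading of 7.0 % carries a scatter of 0.5 percentage points, so I let the gap stand.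
- My second doubt was that the north run, the one run at 1 equiv, had 0.15 mol% of catalyst. Its clock read 0.0621 /min, and if I assumed a square-root dependence on loading, that became 0.0507 /min at 0.1 mol%, close to my clock.
- My third doubt I could not compute away: these runs all began at 0.079 M of substrate, and the lowest last reading of substrate was 83.2 %, in the north run, so I could not tell from them whether falling substrate slows the rate too. If it did, my reckoning for epsilon gave 67.2 % substrate instead of 61.4 %. Either way substrate in epsilon came out more than target.
- I committed to the exponential: substrate left 88.5 % in delta, 78.4 % in gamma and 61.4 % in epsilon.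
- The forecast gave 88 %, 78 % and 61.5 % for these flasks, in its words “Substrate therefore remains the largest species”.
- The flasks gave substrate in the lead at 87.9 % in delta, 77.3 % in gamma and 59.7 % in epsilon. My epsilon figure stood 1.7 points high, and the clock read back from gamma is 0.0516 /min.

    substrate + free catalyst → catalyst intermediate A (k = 408 /M/s)
    reagent + catalyst intermediate A ⇌ catalyst intermediate B (K = 21.3 /M, k = 520 /M/s)
    catalyst intermediate B → free catalyst + target (k = 24.1 /s)
    2 catalyst intermediate A ⇌ resting dimer, settled at all times (K = 3.24 × 10⁶ /M)
    free catalyst + target ⇌ idle complex (K = 5.53 /M, k = 5.64 /M/s)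

- In delta, the step from substrate and free catalyst, with free catalyst held at its charge, has a half-life of 0.36 min, short against 2.5 min, yet 87.9 % of the substrate stands at that time. The catalyst charged in delta then stood 89.9 % as resting dimer, its resting state, and 2.66 % as free catalyst.
- For the gamma flask left until 20 min, the clock gave 37.8 % substrate left, so more target than substrate. That flask gave 35.6 % substrate, with target leading at 64.3 %.

All runs were computed on assumed constants; noise was put on by code.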